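**Retrosynthetic overview**

1. The last C–C bond made is the C4–C8 interflavan bond: a C4 benzylic cation (quinone-methide type) of an epiafzelechin unit is captured by C8 of intact (−)-epigallocatechin, as in the plant; debenzylation follows.
2. The cation precursor is a 4β-methoxy-2,3-cis-flavan-3-ol. It comes from a trans-3-bromoflavanone by reduction, closure to the 3,4-epoxide cis to the aryl group (inversion at C3) and methanolysis.
3. The flavanone is cut at O1–C2: ring C of the upper unit is closed by an enantioselective chalcone-to-flavanone oxa-Michael cyclisation (chalcone isomerase mimic). This is the only stereocentre set by a catalyst; C3 and C4 are relayed from it.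
4. The chalcone comes from cheap racemic naringenin by benzylation with ring opening.
5. Ring order: rings A and B of the upper unit and all three rings of the lower unit are bought; ring C of the upper unit is the only ring built (step 2); the oxirane of step 4 is transient.

Assumptions: (±)-naringenin and (−)-epigallocatechin (green-tea isolate) are bought; of the two pseudo-enantiomeric cinchona squaramides the quinidine-derived one is taken to give the (2S)-flavanone (otherwise the quinine-derived one is used).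

**Route**

Step 1
Reactants: 1 (±)-naringenin
Product: 3 (E)-1-[2,4-bis(benzyloxy)-6-hydroxyphenyl]-3-[4-(benzyloxy)phenyl]prop-2-en-1-one (tri-O-benzyl naringenin chalcone), via dibenzyl naringenin 2 (not isolated)
Conditions: BnBr (3.6 equiv), K2CO3 (5 equiv), DMF, 80 °C, 12 h
Reagents that add atoms: benzyl bromide, BrCc1ccccc1
Why: Williamson O-benzylation of the 7- and 4'-phenols is followed by base-induced retro-oxa-Michael (E1cB) opening of ring C and benzylation of one of the two now equivalent ortho-phenoxides, the other staying hydrogen-bonded to the carbonyl; no stereocentre remains.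

Step 2
Reactants: 3 tri-O-benzyl naringenin chalcone
Product: 4 (2S)-5,7-bis(benzyloxy)-2-[4-(benzyloxy)phenyl]chroman-4-one
Conditions: N-[3,5-bis(trifluoromethyl)phenyl]-N'-(9-deoxy-epi-quinidin-9-yl)squaramide (10 mol%), toluene, 0 °C → rt, stopped at ca. 75% conversion; unreacted 3 recycled, 4 recrystallised
Reagents that add atoms: none
Why: Proposed new method: enantioselective 6-endo intramolecular oxa-Michael addition (the chalcone isomerase reaction), in which the quinuclidine nitrogen deprotonates the 2'-phenol while the squaramide hydrogen-bonds the enone carbonyl, so the phenoxide adds to one face of C-β and C2 is set as S under kinetic control, the reaction being stopped before the slower retro-addition erodes the ee; the closest known reaction types are the cinchona-thiourea-catalysed cyclisation of activated alkylidene β-keto esters to flavanones and the quinine-catalysed cyclisation of simple 2'-hydroxychalcones.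

Step 3
Reactants: 4 (2S)-tri-O-benzyl flavanone
Product: 6 (2R,3R)-5,7-bis(benzyloxy)-2-[4-(benzyloxy)phenyl]-3-bromochroman-4-one (2,3-trans), via silyl enol ether 5 (not isolated)
Conditions: TMSOTf, Et3N, CH2Cl2, −10 °C; then NBS (1.0 equiv), THF, −78 °C
Reagents that add atoms: N-bromosuccinimide, O=C1CCC(=O)N1Br
Why: Soft enolisation to the silyl enol ether avoids a free enolate (no retro-oxa-Michael, so C2 is kept), and electrophilic α-bromination then occurs on the face of C3 opposite the 2-aryl group to give the 2,3-trans bromide, which is also the thermodynamic epimer.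

Step 4
Reactants: 6 trans-3-bromoflavanone
Product: 9 (2R,3R,4S)-5,7-bis(benzyloxy)-2-[4-(benzyloxy)phenyl]-4-methoxychroman-3-ol (2,3-cis-3,4-trans), via bromohydrin 7 (not isolated), via epoxide 8 (not isolated)
Conditions: NaBH4, THF/MeOH, −20 °C; then K2CO3, MeOH, 0 → 40 °C
Reagents that add atoms: methanol, CO
Why: Axial hydride delivery to the α-bromo ketone gives the all-equatorial 2,3-trans-3,4-trans bromohydrin, whose 4-alkoxide displaces bromide from the rear (halohydrin-to-epoxide closure, inversion at C3, oxygen now cis to the 2-aryl group), and the very electron-rich benzylic epoxide is opened at C4 by methanol with inversion (solvolysis through the alkoxy-stabilised benzylic cation), leaving the 3-OH cis to the aryl group.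

Step 5
Reactants: 9 4β-methoxy-tri-O-benzyl-epiafzelechin; 10 (−)-epigallocatechin
Product: 11 5,7,4'-tri-O-benzyl-epiafzelechin-(4β→8)-epigallocatechin
Conditions: 10 (4 equiv, excess recovered), BF3·OEt2 (0.5 equiv), THF/CH2Cl2 (1:1), −40 → 0 °C, argon
Reagents that add atoms: none
Why: Lewis-acid ionisation of the 4-methoxy group gives the ring A-stabilised C4 benzylic cation (the biosynthetic extension unit), which undergoes Friedel–Crafts alkylation by the most nucleophilic position (C8) of epigallocatechin on the face anti to the 3-OH and the 2-aryl group, so the 4β (3,4-trans) linkage forms by substrate control.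

Step 6
Reactants: 11 tri-O-benzyl dimer
Product: 12 epiafzelechin-(4β→8)-epigallocatechin (CNP0290824.1)
Conditions: H2 (1 atm), Pd(OH)2/C, THF/MeOH/H2O, rt; Sephadex LH-20
Reagents that add atoms: none
Why: Hydrogenolysis of the three benzyl ethers under neutral conditions leaves the interflavan bond, the pyran C–O bonds and all five stereocentres untouched.

**Compound list**

1 | (±)-naringenin, racemic 5,7-dihydroxy-2-(4-hydroxyphenyl)chroman-4-one | O=C1CC(c2ccc(O)cc2)Oc2cc(O)cc(O)c12 | starting material
2 | (±)-7,4'-di-O-benzylnaringenin, racemic 7-(benzyloxy)-2-[4-(benzyloxy)phenyl]-5-hydroxychroman-4-one | O=C1CC(c2ccc(OCc3ccccc3)cc2)Oc2cc(OCc3ccccc3)cc(O)c12 | intermediate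
3 | (E)-1-[2,4-bis(benzyloxy)-6-hydroxyphenyl]-3-[4-(benzyloxy)phenyl]prop-2-en-1-one | O=C(/C=C/c1ccc(OCc2ccccc2)cc1)c1c(O)cc(OCc2ccccc2)cc1OCc1ccccc1 | intermediate
4 | (2S)-5,7-bis(benzyloxy)-2-[4-(benzyloxy)phenyl]chroman-4-one | c1ccc(COc2ccc([C@H]3Oc4cc(OCc5ccccc5)cc(OCc5ccccc5)c4C(=O)C3)cc2)cc1 | intermediate
5 | (2S)-5,7-bis(benzyloxy)-2-[4-(benzyloxy)phenyl]-4-(trimethylsilyloxy)-2H-chromene | c1ccc(COc2ccc([C@H]3Oc4cc(OCc5ccccc5)cc(OCc5ccccc5)c4C(O[Si](C)(C)C)=C3)cc2)cc1 | intermediate
6 | (2R,3R)-5,7-bis(benzyloxy)-2-[4-(benzyloxy)phenyl]-3-bromochroman-4-one, Br trans to the 2-aryl group | c1ccc(COc2ccc([C@H]3Oc4cc(OCc5ccccc5)cc(OCc5ccccc5)c4C(=O)[C@@H]3Br)cc2)cc1 | intermediate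
7 | (2R,3S,4R)-5,7-bis(benzyloxy)-2-[4-(benzyloxy)phenyl]-3-bromochroman-4-ol, 2,3-trans-3,4-trans | c1ccc(COc2ccc([C@H]3Oc4cc(OCc5ccccc5)cc(OCc5ccccc5)c4[C@@H](O)[C@@H]3Br)cc2)cc1 | intermediate
8 | (2R,3R,4R)-5,7-bis(benzyloxy)-2-[4-(benzyloxy)phenyl]-3,4-epoxychroman (flavan numbering), oxirane oxygen cis to the 2-aryl group | c1ccc(COc2ccc([C@H]3Oc4cc(OCc5ccccc5)cc(OCc5ccccc5)c4[C@H]4O[C@@H]34)cc2)cc1 | intermediate
9 | (2R,3R,4S)-5,7-bis(benzyloxy)-2-[4-(benzyloxy)phenyl]-4-methoxychroman-3-ol, 3-OH cis to aryl, 4-OMe trans to 3-OH | c1ccc(COc2ccc([C@H]3Oc4cc(OCc5ccccc5)cc(OCc5ccccc5)c4[C@H](OC)[C@H]3O)cc2)cc1 | intermediate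
10 | (−)-epigallocatechin, (2R,3R)-2-(3,4,5-trihydroxyphenyl)chroman-3,5,7-triol | Oc1cc(O)c2c(c1)O[C@H](c1cc(O)c(O)c(O)c1)[C@H](O)C2 | starting material
11 | 5,7,4'-tri-O-benzyl-epiafzelechin-(4β→8)-epigallocatechin; upper unit 2,3-cis-3,4-trans, all centres as in the target | c1ccc(COc2ccc([C@H]3Oc4cc(OCc5ccccc5)cc(OCc5ccccc5)c4[C@H](c4c(O)cc(O)c5c4O[C@H](c4cc(O)c(O)c(O)c4)[C@H](O)C5)[C@H]3O)cc2)cc1 | intermediate
12 | epiafzelechin-(4β→8)-epigallocatechin; upper unit (2R,3R,4R), lower unit (2R,3R) | Oc1ccc([C@H]2Oc3cc(O)cc(O)c3[C@H](c3c(O)cc(O)c4c3O[C@H](c3cc(O)c(O)c(O)c3)[C@H](O)C4)[C@H]2O)cc1 | target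

**Count**

Total steps: 6. Longest linear sequence: 6 (1 → 12); 10 enters at step 5.

**Steps most likely to fail, with fallbacks**

Step 2. The 6'-benzyloxy chalcone cyclises reluctantly and reversibly, so conversion and ee may be poor. A minor enantiomer would surface as a separable diastereomer of 11, but the material would be lost. The fallback sets out from 3 and comes back at 4. Chalcone 3 is cyclised without control (NaOAc, EtOH, reflux) to the racemic flavanone F1. F1 is then reduced by asymmetric transfer hydrogenation under dynamic kinetic resolution ([RuCl(p-cymene)((S,S)-TsDPEN)], HCO2H/Et3N, DBU, 40 °C). Under these conditions F1 racemises through the same ring-opening and ring-closing (retro-oxa-Michael and oxa-Michael), while only the (2S)-ketone is reduced, giving the cis-flavan-4-ol F2. Re-oxidation of the benzylic alcohol (MnO2, CH2Cl2) returns 4 with catalyst-controlled ee, at the cost of one extra step.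

Step 4. The hydride may attack the wrong face, giving the 3,4-cis bromohydrin that cannot close to the epoxide, or base may dehydrobrominate residual 6 to the flavone. The fallback sets out from 4 (bypassing 6) and comes back at 7. Flavanone 4 is reduced (NaBH4, MeOH) to the 4-epimeric flavan-4-ols F3, which are dehydrated (PPTS, toluene, 80 °C) to the (2S)-flav-3-ene F4. Addition of HOBr (N-bromoacetamide, THF/H2O, −20 °C) puts bromine on C3 anti to the 2-aryl group and water on benzylic C4 anti to bromine. This gives bromohydrin 7 by stereospecific anti-addition instead of by hydride face selectivity. K2CO3/MeOH then carries 7 on to 9 as in step 4.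

Step 5. Free epigallocatechin may give a C8/C6 mixture and over-alkylation, and may sequester BF3. The fallback sets out from 9 and 10 and comes back at 12. Compound 10 is benzylated (NaH, BnBr, DMF, −20 → 0 °C) to penta-O-benzyl-epigallocatechin F5. Compound 9 is coupled with F5 (3 equiv) under catalytic TMSOTf (CH2Cl2, −78 °C); a benzylated nucleophile of this kind reacts at C8 only, giving the octa-O-benzyl dimer F6. Hydrogenolysis (H2, Pd(OH)2/C, THF/MeOH/H2O) of all eight benzyl ethers gives 12 directly.

**Further compounds**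

F1 | step 2 | racemic 5,7-bis(benzyloxy)-2-[4-(benzyloxy)phenyl]chroman-4-one | O=C1CC(c2ccc(OCc3ccccc3)cc2)Oc2cc(OCc3ccccc3)cc(OCc3ccccc3)c12
F2 | step 2 | (2S,4S)-5,7-bis(benzyloxy)-2-[4-(benzyloxy)phenyl]chroman-4-ol, 2,4-cis | c1ccc(COc2ccc([C@H]3Oc4cc(OCc5ccccc5)cc(OCc5ccccc5)c4[C@@H](O)C3)cc2)cc1
F3 | step 4 | (2S)-5,7-bis(benzyloxy)-2-[4-(benzyloxy)phenyl]chroman-4-ol, mixture of C4 epimers | c1ccc(COc2ccc([C@H]3Oc4cc(OCc5ccccc5)cc(OCc5ccccc5)c4C(O)C3)cc2)cc1
F4 | step 4 | (2S)-5,7-bis(benzyloxy)-2-[4-(benzyloxy)phenyl]-2H-chromene | c1ccc(COc2ccc([C@H]3Oc4cc(OCc5ccccc5)cc(OCc5ccccc5)c4C=C3)cc2)cc1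
F5 | step 5 | 5,7,3',4',5'-penta-O-benzyl-(−)-epigallocatechin, (2R,3R) | c1ccc(COc2cc(OCc3ccccc3)c3c(c2)O[C@H](c2cc(OCc4ccccc4)c(OCc4ccccc4)c(OCc4ccccc4)c2)[C@H](O)C3)cc1
F6 | step 5 | octa-O-benzyl-epiafzelechin-(4β→8)-epigallocatechin, all centres as in the target | c1ccc(COc2ccc([C@H]3Oc4cc(OCc5ccccc5)cc(OCc5ccccc5)c4[C@H](c4c(OCc5ccccc5)cc(OCc5ccccc5)c5c4O[C@H](c4cc(OCc6ccccc6)c(OCc6ccccc6)c(OCc6ccccc6)c4)[C@H](O)C5)[C@H]3O)cc2)cc1
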